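## Retrosynthetic overview

1. Leachianone A 22 comes from flavanone 20 by removal of one allyl carbonate and two TIPS ethers. Ring C (the pyranone) is the only ring that is built; it is closed last, by an intramolecular Mitsunobu O1–C2 etherification with inversion from the (R)-aldol 19.
2. Aldol 19 comes from the key C2–C3 bond: an intermolecular, catalyst-controlled Mukaiyama aldol between enol silane 15 (from ring A acetophenone 14) and ring B aldehyde 17.
3. Ketone 14 comes from a Negishi sp3–sp2 coupling of (S)-lavandulylzinc iodide 13 with iodophenol 12. Iodophenol 12 comes from 2,4,6-trihydroxyacetophenone 10; its one chelated OH stays free, directs iodination to its ortho position and later becomes O1, which places the side chain at C-8.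
4. Lavandulyl iodide 9 comes from an Evans deconjugative alkylation of N-senecioyl oxazolidinone 4 with prenyl bromide 5, then LiBH4 reduction and iodination.
5. Rings A and B are bought as arenes (10 and 16).

Assumption: in step 10 the (R,R)-bisphosphoramide is taken to direct the enol silane to the Re face of the aryl aldehyde; a Mosher ester check on 19 confirms this, and the mirror-image catalyst is used unchanged otherwise if the check says the opposite.

## Route

Step 1
Reactants: 1 (4S)-4-benzyl-1,3-oxazolidin-2-one; 2 3-methylbut-2-enoyl chloride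
Product: 4 (4S)-4-benzyl-3-(3-methylbut-2-enoyl)-1,3-oxazolidin-2-one, via lithium oxazolidinide 3 (not isolated)
Conditions: n-BuLi (1.0 equiv), THF, −78 °C; then 2, −78 → 0 °C
Reagents that add atoms: n-butyllithium, [Li]CCCC (gives the lithium of 3; none of its atoms stay in 4)
Why: N-acylation of the lithiated Evans oxazolidinone with the acid chloride is fast at −78 °C and avoids the vinylketene (deconjugation) pathway that amine bases open.

Step 2
Reactants: 4 (4S)-4-benzyl-3-(3-methylbut-2-enoyl)-1,3-oxazolidin-2-one; 5 1-bromo-3-methylbut-2-ene (prenyl bromide)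
Product: 7 (4S)-4-benzyl-3-[(2S)-5-methyl-2-(prop-1-en-2-yl)hex-4-enoyl]-1,3-oxazolidin-2-one, via sodium dienolate 6 (not isolated)
Conditions: NaN(SiMe3)2 (1.1 equiv), THF, −78 °C, 45 min; then 5 (3 equiv), −78 → −45 °C; chromatography to a single diastereomer
Reagents that add atoms: sodium bis(trimethylsilyl)amide, [Na+].C[Si](C)(C)[N-][Si](C)(C)C (gives the sodium of 6; none of its atoms stay in 7)
Why: Evans asymmetric alkylation in its deconjugative form: γ-deprotonation gives the chelated (Z)-dienolate, which takes prenyl bromide at the α-carbon on the face away from the benzyl group and so sets the (2S) centre, the future lavandulyl stereocentre.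

Step 3
Reactants: 7 (4S)-4-benzyl-3-[(2S)-5-methyl-2-(prop-1-en-2-yl)hex-4-enoyl]-1,3-oxazolidin-2-one
Product: 8 (2S)-5-methyl-2-(prop-1-en-2-yl)hex-4-en-1-ol [(S)-lavandulol]
Conditions: LiBH4 (1.2 equiv), H2O (1.2 equiv), Et2O, 0 °C
Reagents that add atoms: none
Why: Reductive cleavage of the imide by hydride attack at the exocyclic carbonyl gives the primary alcohol without touching the isolated alkenes or the α-stereocentre, and the auxiliary is recovered.

Step 4
Reactants: 8 (2S)-5-methyl-2-(prop-1-en-2-yl)hex-4-en-1-ol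
Product: 9 (3S)-3-(iodomethyl)-2,6-dimethylhepta-1,5-diene [(S)-lavandulyl iodide]
Conditions: I2, PPh3, imidazole, CH2Cl2, 0 °C → rt
Reagents that add atoms: iodine, [I][I]
Why: Appel-type (Garegg–Samuelsson) iodination is an SN2 displacement at the primary carbon, so the neighbouring stereocentre is not involved.

Step 5
Reactants: 10 1-(2,4,6-trihydroxyphenyl)ethanone
Product: 11 1-[2-hydroxy-4,6-bis(triisopropylsilyloxy)phenyl]ethanone
Conditions: TIPSCl (2.3 equiv), imidazole (5 equiv), DMAP (cat.), DMF, 0 → 40 °C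
Reagents that add atoms: triisopropylsilyl chloride, CC(C)[Si](Cl)(C(C)C)C(C)C
Why: Phenol silylation takes the 4-OH and one of the two equivalent ortho OH groups, while the last OH is locked in a hydrogen bond to the ketone and stays free; this OH later becomes O1.

Step 6
Reactants: 11 1-[2-hydroxy-4,6-bis(triisopropylsilyloxy)phenyl]ethanone
Product: 12 1-[2-hydroxy-3-iodo-4,6-bis(triisopropylsilyloxy)phenyl]ethanone
Conditions: N-iodosuccinimide (1.05 equiv), CH2Cl2, 0 °C, dark
Reagents that add atoms: N-iodosuccinimide, O=C1CCC(=O)N1I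
Why: Electrophilic aromatic iodination goes ortho to the free phenol (C-3), because the only other open position (C-5) is shielded by two flanking OTIPS groups.

Step 7
Reactants: 9 (3S)-3-(iodomethyl)-2,6-dimethylhepta-1,5-diene; 12 1-[2-hydroxy-3-iodo-4,6-bis(triisopropylsilyloxy)phenyl]ethanone
Product: 14 1-{2-hydroxy-3-[(2R)-5-methyl-2-(prop-1-en-2-yl)hex-4-en-1-yl]-4,6-bis(triisopropylsilyloxy)phenyl}ethanone, via lavandulylzinc iodide 13 (not isolated)
Conditions: 9 (1.8 equiv), Zn (3 equiv, activated with BrCH2CH2Br and Me3SiCl), LiCl, THF, 40 °C; then 12 (1.0 equiv), Pd(OAc)2 (5 mol %), SPhos (10 mol %), THF, 25 → 50 °C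
Reagents that add atoms: zinc, [Zn] (ends in 13 only; none of it stays in 14)
Why: Negishi sp3–sp2 coupling of a primary alkylzinc with a hindered aryl iodide under Pd/SPhos tolerates the chelated phenol and the ketone; the stereocentre is β to zinc and untouched, and its descriptor changes from S to R only because the CIP priorities change.

Step 8
Reactants: 14 1-{2-hydroxy-3-[(2R)-5-methyl-2-(prop-1-en-2-yl)hex-4-en-1-yl]-4,6-bis(triisopropylsilyloxy)phenyl}ethanone
Product: 15 trimethyl[(1-{3-[(2R)-5-methyl-2-(prop-1-en-2-yl)hex-4-en-1-yl]-4,6-bis(triisopropylsilyloxy)-2-(trimethylsilyloxy)phenyl}ethenyl)oxy]silane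
Conditions: Me3SiOTf (2.4 equiv), Et3N (3.5 equiv), CH2Cl2, 0 °C → rt; pentane extraction, used crude
Reagents that add atoms: trimethylsilyl trifluoromethanesulfonate, C[Si](C)(C)OS(=O)(=O)C(F)(F)F
Why: Soft enolisation and O-silylation give the only possible (terminal) enol silane of the methyl ketone and cap the phenol in the same operation.

Step 9
Reactants: 16 4-hydroxy-2-methoxybenzaldehyde
Product: 17 4-formyl-3-methoxyphenyl prop-2-en-1-yl carbonate
Conditions: allyl chloroformate (1.2 equiv), pyridine, CH2Cl2, 0 °C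
Reagents that add atoms: allyl chloroformate, C=CCOC(=O)Cl
Why: O-acylation gives an electron-withdrawing allyl carbonate that makes the aldehyde more electrophilic, keeps the later benzylic carbinol from ionising, and is removable under neutral conditions.

Step 10
Reactants: 15 trimethyl[(1-{3-[(2R)-5-methyl-2-(prop-1-en-2-yl)hex-4-en-1-yl]-4,6-bis(triisopropylsilyloxy)-2-(trimethylsilyloxy)phenyl}ethenyl)oxy]silane; 17 4-formyl-3-methoxyphenyl prop-2-en-1-yl carbonate
Product: 19 4-[(1R)-1-hydroxy-3-{2-hydroxy-3-[(2R)-5-methyl-2-(prop-1-en-2-yl)hex-4-en-1-yl]-4,6-bis(triisopropylsilyloxy)phenyl}-3-oxopropyl]-3-methoxyphenyl prop-2-en-1-yl carbonate, via trichlorosilyl aldolate 18 (not isolated)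
Conditions: 17 (1.3 equiv), SiCl4 (1.5 equiv), (R,R)-bisphosphoramide [two (R)-N,N'-dimethyl-1,1'-binaphthyl-2,2'-diamine phosphoramide units joined by a pentane-1,5-diyl chain] (5 mol %), i-Pr2NEt (10 mol %), CH2Cl2, −78 °C, 8 h; cold aq NaHCO3/KH2PO4, then 5 % aq citric acid wash
Reagents that add atoms: silicon tetrachloride, Cl[Si](Cl)(Cl)Cl (gives the SiCl3 group of 18; none of it stays in 19)
Why: Lewis base-catalysed enantioselective Mukaiyama aldol: the chiral phosphoramide-bound trichlorosilyl cation activates the aryl aldehyde and exposes its Re face to the methyl ketone enol silane, giving the (R)-carbinol under catalyst control; work-up frees the phenol.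

Step 11
Reactants: 19 4-[(1R)-1-hydroxy-3-{2-hydroxy-3-[(2R)-5-methyl-2-(prop-1-en-2-yl)hex-4-en-1-yl]-4,6-bis(triisopropylsilyloxy)phenyl}-3-oxopropyl]-3-methoxyphenyl prop-2-en-1-yl carbonate
Product: 20 3-methoxy-4-[(2S)-8-[(2R)-5-methyl-2-(prop-1-en-2-yl)hex-4-en-1-yl]-4-oxo-5,7-bis(triisopropylsilyloxy)-3,4-dihydro-2H-chromen-2-yl]phenyl prop-2-en-1-yl carbonate
Conditions: PPh3 (1.5 equiv), DIAD (1.5 equiv), THF (0.02 M), 0 °C → rt
Reagents that add atoms: none
Why: Intramolecular Mitsunobu etherification: the only free phenol (the chelated 2-OH next to the lavandulyl group) displaces the activated benzylic alcohol in a 6-exo SN2 with inversion, turning the (R)-carbinol into the (2S)-flavanone and closing ring C with the side chain at C-8.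

Step 12
Reactants: 20 3-methoxy-4-[(2S)-8-[(2R)-5-methyl-2-(prop-1-en-2-yl)hex-4-en-1-yl]-4-oxo-5,7-bis(triisopropylsilyloxy)-3,4-dihydro-2H-chromen-2-yl]phenyl prop-2-en-1-yl carbonate
Product: 21 (2S)-2-(4-hydroxy-2-methoxyphenyl)-8-[(2R)-5-methyl-2-(prop-1-en-2-yl)hex-4-en-1-yl]-5,7-bis(triisopropylsilyloxy)-2,3-dihydro-4H-chromen-4-one
Conditions: Pd(PPh3)4 (5 mol %), dimedone (3 equiv), THF, rt
Reagents that add atoms: none
Why: Tsuji–Trost deallylation: zerovalent palladium ionises the allyl carbonate, CO2 is lost and the allyl group is passed to the acidic scavenger, so the phenol is freed without base and C-2 and the isolated alkenes are untouched.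

Step 13
Reactants: 21 (2S)-2-(4-hydroxy-2-methoxyphenyl)-8-[(2R)-5-methyl-2-(prop-1-en-2-yl)hex-4-en-1-yl]-5,7-bis(triisopropylsilyloxy)-2,3-dihydro-4H-chromen-4-one
Product: 22 leachianone A
Conditions: Bu4NF (2.5 equiv), AcOH (2.5 equiv), THF, 0 °C → rt
Reagents that add atoms: none
Why: Fluoride desilylation buffered with acetic acid removes both aryl TIPS ethers without the base that would epimerise C-2 by retro-oxa-Michael opening and without the strong acid that would cyclise a phenol onto the lavandulyl alkenes.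

## Compound list

1 | (4S)-4-benzyl-1,3-oxazolidin-2-one | O=C1N[C@@H](Cc2ccccc2)CO1 | starting material
2 | 3-methylbut-2-enoyl chloride | CC(C)=CC(=O)Cl | starting material
3 | lithium (4S)-4-benzyl-2-oxo-1,3-oxazolidin-3-ide | [Li+].O=C1[N-][C@@H](Cc2ccccc2)CO1 | intermediate (not isolated)
4 | (4S)-4-benzyl-3-(3-methylbut-2-enoyl)-1,3-oxazolidin-2-one | CC(C)=CC(=O)N1C(=O)OC[C@@H]1Cc1ccccc1 | intermediate
5 | 1-bromo-3-methylbut-2-ene (prenyl bromide) | CC(C)=CCBr | starting material
6 | sodium (1Z)-1-[(4S)-4-benzyl-2-oxo-1,3-oxazolidin-3-yl]-3-methylbuta-1,3-dien-1-olate | [Na+].C=C(C)/C=C(\[O-])N1C(=O)OC[C@@H]1Cc1ccccc1 | intermediate (not isolated)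
7 | (4S)-4-benzyl-3-[(2S)-5-methyl-2-(prop-1-en-2-yl)hex-4-enoyl]-1,3-oxazolidin-2-one | C=C(C)[C@H](CC=C(C)C)C(=O)N1C(=O)OC[C@@H]1Cc1ccccc1 | intermediate
8 | (2S)-5-methyl-2-(prop-1-en-2-yl)hex-4-en-1-ol, (S)-lavandulol | C=C(C)[C@H](CC=C(C)C)CO | intermediate
9 | (3S)-3-(iodomethyl)-2,6-dimethylhepta-1,5-diene, (S)-lavandulyl iodide | C=C(C)[C@H](CC=C(C)C)CI | intermediate
10 | 1-(2,4,6-trihydroxyphenyl)ethanone | CC(=O)c1c(O)cc(O)cc1O | starting material
11 | 1-[2-hydroxy-4,6-bis(triisopropylsilyloxy)phenyl]ethanone | CC(=O)c1c(O)cc(O[Si](C(C)C)(C(C)C)C(C)C)cc1O[Si](C(C)C)(C(C)C)C(C)C | intermediate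
12 | 1-[2-hydroxy-3-iodo-4,6-bis(triisopropylsilyloxy)phenyl]ethanone | CC(=O)c1c(O)c(I)c(O[Si](C(C)C)(C(C)C)C(C)C)cc1O[Si](C(C)C)(C(C)C)C(C)C | intermediate
13 | iodo[(2S)-5-methyl-2-(prop-1-en-2-yl)hex-4-en-1-yl]zinc, lavandulylzinc iodide | C=C(C)[C@H](CC=C(C)C)C[Zn]I | intermediate (not isolated)
14 | 1-{2-hydroxy-3-[(2R)-5-methyl-2-(prop-1-en-2-yl)hex-4-en-1-yl]-4,6-bis(triisopropylsilyloxy)phenyl}ethanone | C=C(C)[C@H](CC=C(C)C)Cc1c(O)c(C(C)=O)c(O[Si](C(C)C)(C(C)C)C(C)C)cc1O[Si](C(C)C)(C(C)C)C(C)C | intermediate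
15 | trimethyl[(1-{3-[(2R)-5-methyl-2-(prop-1-en-2-yl)hex-4-en-1-yl]-4,6-bis(triisopropylsilyloxy)-2-(trimethylsilyloxy)phenyl}ethenyl)oxy]silane | C=C(C)[C@H](CC=C(C)C)Cc1c(O[Si](C)(C)C)c(C(=C)O[Si](C)(C)C)c(O[Si](C(C)C)(C(C)C)C(C)C)cc1O[Si](C(C)C)(C(C)C)C(C)C | intermediate
16 | 4-hydroxy-2-methoxybenzaldehyde | COc1cc(O)ccc1C=O | starting material
17 | 4-formyl-3-methoxyphenyl prop-2-en-1-yl carbonate | C=CCOC(=O)Oc1ccc(C=O)c(OC)c1 | intermediate
18 | 3-methoxy-4-[(1R)-3-{3-[(2R)-5-methyl-2-(prop-1-en-2-yl)hex-4-en-1-yl]-4,6-bis(triisopropylsilyloxy)-2-(trimethylsilyloxy)phenyl}-3-oxo-1-(trichlorosilyloxy)propyl]phenyl prop-2-en-1-yl carbonate | C=C(C)[C@H](CC=C(C)C)Cc1c(O[Si](C)(C)C)c(C(=O)C[C@@H](O[Si](Cl)(Cl)Cl)c2ccc(OC(=O)OCC=C)cc2OC)c(O[Si](C(C)C)(C(C)C)C(C)C)cc1O[Si](C(C)C)(C(C)C)C(C)C | intermediate (not isolated)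
19 | 4-[(1R)-1-hydroxy-3-{2-hydroxy-3-[(2R)-5-methyl-2-(prop-1-en-2-yl)hex-4-en-1-yl]-4,6-bis(triisopropylsilyloxy)phenyl}-3-oxopropyl]-3-methoxyphenyl prop-2-en-1-yl carbonate | C=C(C)[C@H](CC=C(C)C)Cc1c(O)c(C(=O)C[C@@H](O)c2ccc(OC(=O)OCC=C)cc2OC)c(O[Si](C(C)C)(C(C)C)C(C)C)cc1O[Si](C(C)C)(C(C)C)C(C)C | intermediate
20 | 3-methoxy-4-[(2S)-8-[(2R)-5-methyl-2-(prop-1-en-2-yl)hex-4-en-1-yl]-4-oxo-5,7-bis(triisopropylsilyloxy)-3,4-dihydro-2H-chromen-2-yl]phenyl prop-2-en-1-yl carbonate | C=C(C)[C@H](CC=C(C)C)Cc1c(O[Si](C(C)C)(C(C)C)C(C)C)cc(O[Si](C(C)C)(C(C)C)C(C)C)c2c1O[C@H](c1ccc(OC(=O)OCC=C)cc1OC)CC2=O | intermediate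
21 | (2S)-2-(4-hydroxy-2-methoxyphenyl)-8-[(2R)-5-methyl-2-(prop-1-en-2-yl)hex-4-en-1-yl]-5,7-bis(triisopropylsilyloxy)-2,3-dihydro-4H-chromen-4-one | C=C(C)[C@H](CC=C(C)C)Cc1c(O[Si](C(C)C)(C(C)C)C(C)C)cc(O[Si](C(C)C)(C(C)C)C(C)C)c2c1O[C@H](c1ccc(O)cc1OC)CC2=O | intermediate
22 | leachianone A, (2S)-5,7-dihydroxy-2-(4-hydroxy-2-methoxyphenyl)-8-[(2R)-5-methyl-2-(prop-1-en-2-yl)hex-4-en-1-yl]-2,3-dihydro-4H-chromen-4-one | C=C(C)[C@H](CC=C(C)C)Cc1c(O)cc(O)c2c1O[C@H](c1ccc(O)cc1OC)CC2=O | target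

## Step count and risks

Total step count: 13.
Longest linear sequence: 10 steps (1, 2, 3, 4, 7, 8, 10, 11, 12, 13). Steps 5–6 and step 9 are the two side branches.

The three steps most likely to fail:

**Step 10 (catalytic asymmetric aldol).** The enol silane is di-ortho-substituted and the aldehyde carries an ortho-methoxy group, so rate or enantioselectivity may fall short of the values known for simple partners. The fallback gives up catalyst control and sets out from 14 and 17. Ketone 14 is converted with LiN(SiMe3)2 (2.2 equiv, THF, −78 °C) into its dilithium phenoxide–enolate, the dianion F1, which adds to 17 without stereocontrol. This gives 19 together with its carbinol epimer, the (1S)-aldol F2, in about equal amounts. The two are diastereomers because of the lavandulyl centre and are separated by preparative HPLC on a cellulose tris(3,5-dimethylphenylcarbamate) phase. The route is rejoined at 19; F2 is not lost, because it can be fed into the chalcone pathway described next.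

**Step 11 (Mitsunobu ring closure).** E1cB loss of the activated hydroxyl to the chalcone, or partial ionisation at the ortho-methoxybenzylic carbon, can lower yield or stereochemical purity. The fallback changes the ring-closing bond formation from SN2 to conjugate addition and sets out from 19. Catalytic DBU in toluene dehydrates 19 to the (E)-chalcone F3. F3 is then cyclised by intramolecular oxa-Michael addition (the biomimetic chalcone–flavanone isomerisation) with a quinine-derived bifunctional thiourea. This gives 20 together with its C-2 epimer, the (2R)-flavanone F4. The epimers are separated by preparative HPLC on a chiral stationary phase, F4 is re-equilibrated through F3 with DBU and recycled, and the route is rejoined at 20.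

**Step 7 (zinc insertion and Negishi coupling).** Insertion into the β-branched homoallylic iodide can be slow or leak through radical pathways, and the hindered, phenol-bearing aryl iodide is a demanding partner. The fallback replaces the zinc manifold by a boron ate complex and sets out from 9 and 12. Lithium–iodine exchange on 9 (t-BuLi, 2.1 equiv, Et2O, −78 °C) gives lavandulyllithium F5 with no radical or protic step near the stereocentre. B-methoxy-9-borabicyclo[3.3.1]nonane traps it as the lithium borate F6. F6 is coupled with 12 in a B-alkyl Suzuki–Miyaura reaction (PdCl2(dppf), AsPh3, DMF/THF, rt → 45 °C, no added aqueous base, so the aryl silyl ethers survive). The route is rejoined at 14.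

## Further compounds

F1 | step 10 | dilithium 2-(1-oxidoethenyl)-6-[(2R)-5-methyl-2-(prop-1-en-2-yl)hex-4-en-1-yl]-3,5-bis(triisopropylsilyloxy)phenolate | [Li+].[Li+].C=C(C)[C@H](CC=C(C)C)Cc1c([O-])c(C(=C)[O-])c(O[Si](C(C)C)(C(C)C)C(C)C)cc1O[Si](C(C)C)(C(C)C)C(C)C
F2 | step 10 | 4-[(1S)-1-hydroxy-3-{2-hydroxy-3-[(2R)-5-methyl-2-(prop-1-en-2-yl)hex-4-en-1-yl]-4,6-bis(triisopropylsilyloxy)phenyl}-3-oxopropyl]-3-methoxyphenyl prop-2-en-1-yl carbonate | C=C(C)[C@H](CC=C(C)C)Cc1c(O)c(C(=O)C[C@H](O)c2ccc(OC(=O)OCC=C)cc2OC)c(O[Si](C(C)C)(C(C)C)C(C)C)cc1O[Si](C(C)C)(C(C)C)C(C)C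
F3 | step 11 | 4-[(1E)-3-{2-hydroxy-3-[(2R)-5-methyl-2-(prop-1-en-2-yl)hex-4-en-1-yl]-4,6-bis(triisopropylsilyloxy)phenyl}-3-oxoprop-1-en-1-yl]-3-methoxyphenyl prop-2-en-1-yl carbonate | C=C(C)[C@H](CC=C(C)C)Cc1c(O)c(C(=O)/C=C/c2ccc(OC(=O)OCC=C)cc2OC)c(O[Si](C(C)C)(C(C)C)C(C)C)cc1O[Si](C(C)C)(C(C)C)C(C)C
F4 | step 11 | 3-methoxy-4-[(2R)-8-[(2R)-5-methyl-2-(prop-1-en-2-yl)hex-4-en-1-yl]-4-oxo-5,7-bis(triisopropylsilyloxy)-3,4-dihydro-2H-chromen-2-yl]phenyl prop-2-en-1-yl carbonate | C=C(C)[C@H](CC=C(C)C)Cc1c(O[Si](C(C)C)(C(C)C)C(C)C)cc(O[Si](C(C)C)(C(C)C)C(C)C)c2c1O[C@@H](c1ccc(OC(=O)OCC=C)cc1OC)CC2=O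
F5 | step 7 | [(2S)-5-methyl-2-(prop-1-en-2-yl)hex-4-en-1-yl]lithium | C=C(C)[C@H](CC=C(C)C)C[Li]
F6 | step 7 | lithium 9-methoxy-9-[(2S)-5-methyl-2-(prop-1-en-2-yl)hex-4-en-1-yl]-9-borabicyclo[3.3.1]nonan-9-uide | [Li+].C=C(C)[C@H](CC=C(C)C)C[B-]1(OC)C2CCCC1CCC2
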